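The numbers in the tables are simulated with made-up constants.

About 0.00236 M s⁻¹ is the number my decision on the next two flasks hangs on: it is the dissolving rate, the fall of c(solid substrate) per second while solid is present and the solution is still thin, read here over the first 10.0 s of the ochre run. The green run, with 0.22 M charged instead of 0.052 M, reads 0.00238 M s⁻¹ over the same seconds, and the amber run at −10 °C reads 0.00254 M s⁻¹, so I carry the rate unchanged across charge and temperature, though taking it to 20 °C is an extrapolation.

| flask | solid substrate | temperature | remark | time |
|---|---|---|---|---|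
| ochre | 0.052 M | −45 °C | run made earlier |  |
| amber | 0.11 M | −10 °C | run made earlier |  |
| green | 0.22 M | −45 °C | run made earlier |  |
| elm | 0.060 M |  | at 20 °C throughout | 4.0 min |
| oak | 0.25 M |  | at −40 °C until 2.0 min, from then on at 20 °C | 4.0 min |

| run | time / s | ring / % | solid substrate / % |
|---|---|---|---|
| ochre | 10.0 | 0 | 54.7 |
| ochre | 20.0 | 0.5 | 21.9 |
| ochre | 30.0 | 1.4 | 0 |
| ochre | 60.0 | 4.1 | 0.2 |
| ochre | 120 | 8.1 | 0.5 |
| amber | 10.0 | 10.2 | 76.9 |
| amber | 12.0 | 13.5 | 73.3 |
| amber | 20.0 | 27.3 | 56.5 |
| amber | 25.0 | 36.2 | 45.9 |
| green | 10.0 | 0.6 | 89.2 |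
| green | 30.0 | 0.2 | 75.2 |
| green | 60.0 | 0.7 | 65.4 |
| green | 80.0 | 1.6 | 60.5 |
| green | 120 | 3.1 | 56.0 |

(standard deviation of a reading: 0.3 percentage points)

- solid, in amounts per volume of the solution: solid substrate
- at the start none of the solid substrate is in solution
- what has only dissolved of solid substrate counts as not reacted

* which of the two ends with the higher amount of ring, in percent of the solid substrate charged ("neither" if they lie within 2 percentage points) (elm / oak / neither)
* ring at the end, in percent of the solid substrate charged, elm
* ring at the end, in percent of the solid substrate charged, oak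

Solid divided by this rate gives a lifetime of the solid, which I call the clearing time. For elm it is 25.5 s, far shorter than the 4.0 min allowed. For oak I take the green run as a guide to the cold stage: its solid lost 0.0968 M in 120 s, so oak should hold about 0.153 M of solid when it warms, and that clears in 65.0 s, about half of the 120 s of warm stage. I therefore leave both charges and the time as they stand, and I commit to no solid substrate remaining in either flask at 4.0 min; this rate does not tell me what share ends as ring.

The forecast says neither, with elm at 98% (92% to 100%) and oak at 96.5% (85% to 100%), on the ground that elm “goes essentially to completion”.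

Elm ends at 89.0% of ring and oak at 84.6%, so elm is ahead by 4.4 percentage points, and elm holds 11.0% of isomer of the product beside its ring, with 0% of solid substrate at 4.00 min.

    starting material → ring (k = 0.00220 s⁻¹, Ea = 74.0 kJ mol⁻¹)
    2 starting material → open dimer (k = 0.0110 M⁻¹ s⁻¹, Ea = 45.0 kJ mol⁻¹)
    solid substrate ⇌ starting material, rate k3*(cs3 - [starting material]) while solid is left; crystals form when [starting material] > cs3 (solubility = 0.0900 M, k = 0.0300 s⁻¹)
    ring ⇌ isomer of the product (K = 0.170, k = 0.0660 s⁻¹, Ea = 68.0 kJ mol⁻¹, ΔH = −3.00 kJ mol⁻¹)
    (constants at −40 °C)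

Oak held 57.9% of solid substrate at 2.00 min, which the dissolving rate clears in 61.4 s, and it holds 0% at 4.00 min. For the neighbouring reading of oak at 2.5 min, the same rate gives 29.6% of solid substrate, and the flask holds 25.9%.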